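The route rests on cutting the C5–C6 bond of ring A of the top catechin unit: this 5,7-dihydroxybenzene, fused to ring C through C4a–C8a, is a 6-methyl-2-pyrone in disguise, the methyl carbon standing where the ring oxygen was. In one flask, methoxide opens the lactone of a pyrano[4,3-b]pyran-5-one and an intramolecular Claisen condensation between the liberated methyl ketone and ester rebuilds the six carbons as aromatic ring A of a 5,7-dihydroxyflav-2-ene, with C4 untouched. The precursor is a (4R)-2,4-diaryl-7-methyl-4H,5H-pyrano[4,3-b]pyran-5-one whose C4 aryl is already ring A of a benzylated, bromine-capped catechin-(4α→6)-epicatechin dimer, so only benzylation, hydroboration and hydrogenolysis remain.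

Key step: step 10

Remarks on the chemistry
- The target is read as catechin-(4α→6)-catechin-(4α→6)-epicatechin: top and middle units (2R,3S,4R), bottom unit (2R,3R).
- Locants follow flavan numbering within each unit, with B-ring positions primed. α is the face of ring C trans to the 3-oxygen of a catechin unit. "10-6-yl" means dimer 10 bonded through C6 of its upper (catechin) unit. α/β is used at C4 because the CIP letter there changes with the protecting groups.
- Design of the precursor: its C4 aryl is ring A of the complete middle–bottom fragment, not a bare protected phloroglucinol ring. The pyran oxygen of the middle unit stands where a masked para-phenol would be, so no flavan ring is built after the key step.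
- The (4R) pyranopyranone carries its C4 aryl on the α face, which is the 4α (4R) configuration of the top unit in the target.
- Assumption: the quinidine-derived 9-amino-9-deoxy-epi primary amine is taken to give the (R) adduct in step 9. If the sense is opposite, the quinine-derived pseudo-enantiomer is used with nothing else changed.

Step 1
Reactants: 1 (−)-epicatechin
Product: 3 3,5,7,3′,4′-penta-O-benzyl-(−)-epicatechin, via tetra-O-benzyl epicatechin 2 (not isolated)
Conditions: BnBr, K2CO3, DMF, 0 °C→rt; then NaH, BnBr, 0 °C→rt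
Reagents that add atoms: benzyl bromide, BrCc1ccccc1
Why: Williamson ether synthesis in two stages, in which carbonate-generated phenoxides are O-benzylated first and NaH then converts the remaining secondary 3-OH into its alkoxide for the fifth benzylation, so that the free-phenol stage is over before strong base is added and C2/C3 are not touched.

Step 2
Reactants: 3 3,5,7,3′,4′-penta-O-benzyl-(−)-epicatechin
Product: 4 8-bromo-3,5,7,3′,4′-penta-O-benzyl-(−)-epicatechin
Conditions: NBS, CH2Cl2, −78 °C→rt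
Reagents that add atoms: N-bromosuccinimide, O=C1CCC(=O)N1Br
Why: Electrophilic aromatic substitution, in which NBS brominates the phloroglucinol-type ring A of benzylated flavan-3-ols selectively at C8, the less hindered of the two activated positions, leaving C6 as the only nucleophilic carbon for step 6.

Step 3
Reactants: 5 (+)-catechin
Product: 7 3,5,7,3′,4′-penta-O-benzyl-(+)-catechin, via tetra-O-benzyl catechin 6 (not isolated)
Conditions: BnBr, K2CO3, DMF, 0 °C→rt; then NaH, BnBr, 0 °C→rt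
Reagents that add atoms: benzyl bromide, BrCc1ccccc1
Why: The same two-stage Williamson ether synthesis as in step 1, applied to the 2,3-trans series without effect on the stereocentres.

Step 4
Reactants: 7 3,5,7,3′,4′-penta-O-benzyl-(+)-catechin
Product: 8 (2R,3S,4S)-4-(2-ethoxyethoxy)-3,5,7,3′,4′-penta-O-benzylcatechin
Conditions: DDQ, 2-ethoxyethanol, CH2Cl2, rt
Reagents that add atoms: 2-ethoxyethanol, CCOCCO
Why: Benzylic oxidation by DDQ (hydride abstraction from C4, assisted by the 5,7-dialkoxy ring A) gives a quinone-methide cation that the alcohol traps, the standard C4 activation of benzylated flavan-3-ols, and the new C4 centre (4β ether expected) is of no consequence because it is ionised again in step 6.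

Step 5
Reactants: 8 (2R,3S,4S)-4-(2-ethoxyethoxy)-3,5,7,3′,4′-penta-O-benzylcatechin
Product: 9 (2R,3S,4S)-8-bromo-4-(2-ethoxyethoxy)-3,5,7,3′,4′-penta-O-benzylcatechin
Conditions: NBS, CH2Cl2, −78 °C→0 °C
Reagents that add atoms: N-bromosuccinimide, O=C1CCC(=O)N1Br
Why: Electrophilic aromatic bromination at C8 as in step 2, where the bromine cap stops self-condensation of the electrophile through C8 and later leaves C6 of this unit as the only free ring A position for formylation.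

Step 6
Reactants: 9 (2R,3S,4S)-8-bromo-4-(2-ethoxyethoxy)-3,5,7,3′,4′-penta-O-benzylcatechin; 4 8-bromo-3,5,7,3′,4′-penta-O-benzyl-(−)-epicatechin
Product: 10 8-bromo-3,5,7,3′,4′-penta-O-benzylcatechin-(4α→6)-8-bromo-3,5,7,3′,4′-penta-O-benzylepicatechin
Conditions: Me3SiOTf (cat.), 4 (3 equiv), CH2Cl2, −78 °C; then Et3N
Reagents that add atoms: none
Why: Lewis-acid-promoted Friedel–Crafts-type interflavan coupling, in which Me3SiOTf ionises the C4 ether to a benzylic cation that C6 of 4 attacks (C8 is blocked in both partners) on the face anti to the 3-benzyloxy group of the 2,3-trans half-chair, which sets the 3,4-trans (4α) linkage while the excess of 4 suppresses oligomerisation.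

Step 7
Reactants: 10 8-bromo-3,5,7,3′,4′-penta-O-benzylcatechin-(4α→6)-8-bromo-3,5,7,3′,4′-penta-O-benzylepicatechin
Product: 12 6-formyl derivative of 10 (CHO on C6 of the upper unit), via iminium chloride 11 (not isolated)
Conditions: POCl3, DMF, 1,2-dichloroethane, 0→60 °C; then aq. NaOAc
Reagents that add atoms: N,N-dimethylformamide, CN(C)C=O; water, O
Why: Vilsmeier–Haack formylation, in which the chloroiminium ion attacks the only unsubstituted ring A carbon, C6 of the upper unit, activated by three oxygen substituents whereas the catechol-ether B rings are much less nucleophilic, and aqueous acetate hydrolyses iminium salt 11 to the aldehyde.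

Step 8
Reactants: 12 6-formyl derivative of 10; 13 3,4-dibenzyloxyacetophenone
Product: 14 (E)-1-[3,4-bis(benzyloxy)phenyl]-3-(10-6-yl)prop-2-en-1-one
Conditions: KOH, EtOH/THF, rt→50 °C
Reagents that add atoms: none
Why: Claisen–Schmidt condensation (crossed aldol addition and E1cB dehydration) between a non-enolisable aldehyde and the acetophenone enolate, which gives the conjugated (E)-enone under thermodynamic control.

Step 9
Reactants: 14 (E)-1-[3,4-bis(benzyloxy)phenyl]-3-(10-6-yl)prop-2-en-1-one; 15 4-hydroxy-6-methyl-2-pyrone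
Product: 17 (4R)-2-[3,4-bis(benzyloxy)phenyl]-7-methyl-4-(10-6-yl)-4H,5H-pyrano[4,3-b]pyran-5-one, via Michael adduct 16 (not isolated)
Conditions: 9-amino-9-deoxy-epi-quinidine (20 mol %), TFA (40 mol %), THF, 40 °C; then TsOH·H2O (cat.), 4 Å MS, toluene, 50 °C
Reagents that add atoms: none
Why: Iminium-catalysed asymmetric Michael addition of a cyclic 1,3-dicarbonyl C-nucleophile to an enone (warfarin-type chemistry) followed by acid-catalysed cyclodehydration of the hemiketal, in which the cinchona primary amine forms the chalcone iminium ion and shields one enone face so that C3 of the pyrone adds to give (R) at the benzylic carbon (catalyst control), and because the substrate is chiral any C4 epimer is a diastereomer removable by chromatography.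

Step 10
Reactants: 17 (4R)-2-[3,4-bis(benzyloxy)phenyl]-7-methyl-4-(10-6-yl)-4H,5H-pyrano[4,3-b]pyran-5-one
Product: 19 2-[3,4-bis(benzyloxy)phenyl]-4-(10-6-yl)-4H-chromene-5,7-diol (flav-2-ene of the top unit, C4 aryl α), via ring-opened keto ester 18 (not isolated)
Conditions: Mg(OMe)2, MeOH/THF, 60 °C; then KOt-Bu, THF, 0→40 °C; then 0.5 M HCl to pH 6, 0 °C
Reagents that add atoms: none
Why: Magnesium-bound methoxide adds to the lactone carbonyl C5, the ring opens to keto ester 18 in which the methyl ester on C4a and the acetonyl group on C8a are held cis on the enol ether double bond, and under tert-butoxide the terminal methyl enolate (the future C6) attacks the ester carbon (C5) in an intramolecular Claisen condensation, after which loss of methoxide and two enolisations give aromatic ring A as its bis-phenoxide. The closest known reactions are the alkoxide recyclisation of 6-methyl-2-pyrones and 3,5-dioxohexanoates (triacetic acid lactone series) to phloroglucinols and the δ-keto ester to cyclohexane-1,3-dione condensation; magnesium methoxide is the usual reagent for opening 4-alkoxy-6-methyl-2-pyrones at the lactone carbonyl, and tert-butoxide supplies the basicity for the closure. The single ring closed, carbocyclic ring A, forms by a 6-(enolendo)-exo-trig closure, the only unstrained mode because the more acidic C8 methylene could only give a four-membered ring and therefore merely equilibrates (Curtin–Hammett). No stereocentre is created, and C4 keeps its configuration because it is not alpha to a carbonyl and its deprotonation would give an antiaromatic 8π pyranyl anion. The step needs attack at the lactone carbonyl and not at C7 or C8a, and C- and not O-acylation, which the magnesium chelate, the bulky non-nucleophilic tert-butoxide and the irreversible aromatisation should secure, while benzyl ethers, aryl bromides and the enol ether are inert to alkoxide.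

Step 11
Reactants: 19 2-[3,4-bis(benzyloxy)phenyl]-4-(10-6-yl)-4H-chromene-5,7-diol
Product: 20 5,7-bis(benzyloxy)-2-[3,4-bis(benzyloxy)phenyl]-4-(10-6-yl)-4H-chromene
Conditions: BnBr, K2CO3, Bu4NI (cat.), DMF, rt→40 °C, argon
Reagents that add atoms: benzyl bromide, BrCc1ccccc1
Why: Williamson ether synthesis on the two new phenoxides under mild carbonate conditions, carried out at once because the free 5,7-dihydroxy-4H-chromene is sensitive to air and acid, with the enol ether and C4 unaffected.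

Step 12
Reactants: 20 5,7-bis(benzyloxy)-2-[3,4-bis(benzyloxy)phenyl]-4-(10-6-yl)-4H-chromene
Product: 22 5,7,3′,4′-tetra-O-benzylcatechin-(4α→6)-[dimer 10] (top 3-OH free; top unit 2R,3S, 2,3-trans-3,4-trans), via C3 alkylborane 21 (not isolated)
Conditions: BH3·THF, THF, 0 °C→rt; then NaOH, H2O2, H2O, 0 °C→rt
Reagents that add atoms: hydrogen peroxide, OO
Why: Hydroboration–oxidation of the cyclic enol ether, in which boron adds to C3 (β to O1) and hydrogen to C2 in a syn fashion on the face opposite the pseudo-axial C4 aryl group (substrate control) and oxidation with retention gives 2R,3S, the 2,3-trans-3,4-trans arrangement of a 4α-linked catechin unit.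

Step 13
Reactants: 22 5,7,3′,4′-tetra-O-benzylcatechin-(4α→6)-[dimer 10]
Product: 23 catechin-(4α→6)-catechin-(4α→6)-epicatechin (CNP0163146.3)
Conditions: H2 (1 atm), Pd(OH)2/C, Et3N (2.2 equiv), THF/MeOH/H2O, rt
Reagents that add atoms: none
Why: Catalytic hydrogenolysis removes all fourteen benzyl ethers and both aryl bromine caps (hydrodehalogenation, with Et3N taking up the HBr so that the acid-labile interflavan bonds survive) without touching any stereocentre.

Compound list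
1 | (−)-epicatechin, (2R,3R)-2-(3,4-dihydroxyphenyl)chromane-3,5,7-triol | Oc1cc(O)c2c(c1)O[C@H](c1ccc(O)c(O)c1)[C@H](O)C2 | starting material
2 | 5,7,3′,4′-tetra-O-benzyl-(−)-epicatechin (3-OH free) | c1c(OCc9ccccc9)cc2c(c1OCc9ccccc9)C[C@@H](O)[C@@H](c8ccc(OCc9ccccc9)c(OCc9ccccc9)c8)O2 | intermediate
3 | 3,5,7,3′,4′-penta-O-benzyl-(−)-epicatechin | c1c(OCc9ccccc9)cc2c(c1OCc9ccccc9)C[C@@H](OCc9ccccc9)[C@@H](c8ccc(OCc9ccccc9)c(OCc9ccccc9)c8)O2 | intermediate
4 | 8-bromo-3,5,7,3′,4′-penta-O-benzyl-(−)-epicatechin (bottom-unit nucleophile) | c1c(OCc9ccccc9)c(Br)c2c(c1OCc9ccccc9)C[C@@H](OCc9ccccc9)[C@@H](c8ccc(OCc9ccccc9)c(OCc9ccccc9)c8)O2 | intermediate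
5 | (+)-catechin, (2R,3S)-2-(3,4-dihydroxyphenyl)chromane-3,5,7-triol | Oc1cc(O)c2c(c1)O[C@H](c1ccc(O)c(O)c1)[C@@H](O)C2 | starting material
6 | 5,7,3′,4′-tetra-O-benzyl-(+)-catechin (3-OH free) | c1c(OCc9ccccc9)cc2c(c1OCc9ccccc9)C[C@H](O)[C@@H](c8ccc(OCc9ccccc9)c(OCc9ccccc9)c8)O2 | intermediate
7 | 3,5,7,3′,4′-penta-O-benzyl-(+)-catechin | c1c(OCc9ccccc9)cc2c(c1OCc9ccccc9)C[C@H](OCc9ccccc9)[C@@H](c8ccc(OCc9ccccc9)c(OCc9ccccc9)c8)O2 | intermediate
8 | (2R,3S,4S)-4-(2-ethoxyethoxy)-3,5,7,3′,4′-penta-O-benzylcatechin (4β ether) | c1c(OCc9ccccc9)cc2c(c1OCc9ccccc9)[C@H](OCCOCC)[C@H](OCc9ccccc9)[C@@H](c8ccc(OCc9ccccc9)c(OCc9ccccc9)c8)O2 | intermediate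
9 | (2R,3S,4S)-8-bromo-4-(2-ethoxyethoxy)-3,5,7,3′,4′-penta-O-benzylcatechin (middle-unit electrophile) | c1c(OCc9ccccc9)c(Br)c2c(c1OCc9ccccc9)[C@H](OCCOCC)[C@H](OCc9ccccc9)[C@@H](c8ccc(OCc9ccccc9)c(OCc9ccccc9)c8)O2 | intermediate
10 | 8-bromo-3,5,7,3′,4′-penta-O-benzylcatechin-(4α→6)-8-bromo-3,5,7,3′,4′-penta-O-benzylepicatechin (upper unit 2,3-trans-3,4-trans; C6–H of the upper unit free) | c3c(OCc9ccccc9)c(Br)c4c(c3OCc9ccccc9)[C@@H](c5c(OCc9ccccc9)c(Br)c6c(c5OCc9ccccc9)C[C@@H](OCc9ccccc9)[C@@H](c8ccc(OCc9ccccc9)c(OCc9ccccc9)c8)O6)[C@H](OCc9ccccc9)[C@@H](c8ccc(OCc9ccccc9)c(OCc9ccccc9)c8)O4 | intermediate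
11 | N,N-dimethyl-(10-6-yl)methaniminium chloride (Vilsmeier adduct) | C[N+](C)=Cc3c(OCc9ccccc9)c(Br)c4c(c3OCc9ccccc9)[C@@H](c5c(OCc9ccccc9)c(Br)c6c(c5OCc9ccccc9)C[C@@H](OCc9ccccc9)[C@@H](c8ccc(OCc9ccccc9)c(OCc9ccccc9)c8)O6)[C@H](OCc9ccccc9)[C@@H](c8ccc(OCc9ccccc9)c(OCc9ccccc9)c8)O4.[Cl-] | intermediate
12 | 6-formyl derivative of 10 (CHO on C6 of the upper unit, between the 5- and 7-benzyloxy groups) | O=Cc3c(OCc9ccccc9)c(Br)c4c(c3OCc9ccccc9)[C@@H](c5c(OCc9ccccc9)c(Br)c6c(c5OCc9ccccc9)C[C@@H](OCc9ccccc9)[C@@H](c8ccc(OCc9ccccc9)c(OCc9ccccc9)c8)O6)[C@H](OCc9ccccc9)[C@@H](c8ccc(OCc9ccccc9)c(OCc9ccccc9)c8)O4 | intermediate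
13 | 3,4-dibenzyloxyacetophenone | CC(=O)c1ccc(OCc2ccccc2)c(OCc2ccccc2)c1 | starting material
14 | (E)-1-[3,4-bis(benzyloxy)phenyl]-3-(10-6-yl)prop-2-en-1-one (chalcone) | O=C(/C=C/c3c(OCc9ccccc9)c(Br)c4c(c3OCc9ccccc9)[C@@H](c5c(OCc9ccccc9)c(Br)c6c(c5OCc9ccccc9)C[C@@H](OCc9ccccc9)[C@@H](c8ccc(OCc9ccccc9)c(OCc9ccccc9)c8)O6)[C@H](OCc9ccccc9)[C@@H](c8ccc(OCc9ccccc9)c(OCc9ccccc9)c8)O4)c8ccc(OCc9ccccc9)c(OCc9ccccc9)c8 | intermediate
15 | 4-hydroxy-6-methyl-2-pyrone | CC1=CC(O)=CC(=O)O1 | starting material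
16 | 3-[(1R)-3-[3,4-bis(benzyloxy)phenyl]-1-(10-6-yl)-3-oxopropyl]-4-hydroxy-6-methyl-2H-pyran-2-one (open form of the Michael adduct, in equilibrium with its cyclic hemiketal) | CC1=CC(O)=C(C(=O)O1)[C@@H](c3c(OCc9ccccc9)c(Br)c4c(c3OCc9ccccc9)[C@@H](c5c(OCc9ccccc9)c(Br)c6c(c5OCc9ccccc9)C[C@@H](OCc9ccccc9)[C@@H](c8ccc(OCc9ccccc9)c(OCc9ccccc9)c8)O6)[C@H](OCc9ccccc9)[C@@H](c8ccc(OCc9ccccc9)c(OCc9ccccc9)c8)O4)CC(=O)c8ccc(OCc9ccccc9)c(OCc9ccccc9)c8 | intermediate
17 | (4R)-2-[3,4-bis(benzyloxy)phenyl]-7-methyl-4-(10-6-yl)-4H,5H-pyrano[4,3-b]pyran-5-one (key-step precursor) | CC1=CC2=C(C(=O)O1)[C@@H](c3c(OCc9ccccc9)c(Br)c4c(c3OCc9ccccc9)[C@@H](c5c(OCc9ccccc9)c(Br)c6c(c5OCc9ccccc9)C[C@@H](OCc9ccccc9)[C@@H](c8ccc(OCc9ccccc9)c(OCc9ccccc9)c8)O6)[C@H](OCc9ccccc9)[C@@H](c8ccc(OCc9ccccc9)c(OCc9ccccc9)c8)O4)C=C(c8ccc(OCc9ccccc9)c(OCc9ccccc9)c8)O2 | intermediate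
18 | methyl (4R)-6-[3,4-bis(benzyloxy)phenyl]-4-(10-6-yl)-2-(2-oxopropyl)-4H-pyran-3-carboxylate | CC(=O)CC1=C(C(=O)OC)[C@@H](c3c(OCc9ccccc9)c(Br)c4c(c3OCc9ccccc9)[C@@H](c5c(OCc9ccccc9)c(Br)c6c(c5OCc9ccccc9)C[C@@H](OCc9ccccc9)[C@@H](c8ccc(OCc9ccccc9)c(OCc9ccccc9)c8)O6)[C@H](OCc9ccccc9)[C@@H](c8ccc(OCc9ccccc9)c(OCc9ccccc9)c8)O4)C=C(c8ccc(OCc9ccccc9)c(OCc9ccccc9)c8)O1 | intermediate
19 | 2-[3,4-bis(benzyloxy)phenyl]-4-(10-6-yl)-4H-chromene-5,7-diol (key-step product; C4 aryl α, configuration of 17 retained) | Oc1cc(O)c2c(c1)OC(c8ccc(OCc9ccccc9)c(OCc9ccccc9)c8)=C[C@@H]2c3c(OCc9ccccc9)c(Br)c4c(c3OCc9ccccc9)[C@@H](c5c(OCc9ccccc9)c(Br)c6c(c5OCc9ccccc9)C[C@@H](OCc9ccccc9)[C@@H](c8ccc(OCc9ccccc9)c(OCc9ccccc9)c8)O6)[C@H](OCc9ccccc9)[C@@H](c8ccc(OCc9ccccc9)c(OCc9ccccc9)c8)O4 | intermediate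
20 | 5,7-bis(benzyloxy)-2-[3,4-bis(benzyloxy)phenyl]-4-(10-6-yl)-4H-chromene (C4 aryl α) | c1(OCc9ccccc9)cc(OCc9ccccc9)c2c(c1)OC(c8ccc(OCc9ccccc9)c(OCc9ccccc9)c8)=C[C@@H]2c3c(OCc9ccccc9)c(Br)c4c(c3OCc9ccccc9)[C@@H](c5c(OCc9ccccc9)c(Br)c6c(c5OCc9ccccc9)C[C@@H](OCc9ccccc9)[C@@H](c8ccc(OCc9ccccc9)c(OCc9ccccc9)c8)O6)[C@H](OCc9ccccc9)[C@@H](c8ccc(OCc9ccccc9)c(OCc9ccccc9)c8)O4 | intermediate
21 | C3 borane (BH2 on C3β, H on C2β) of the top unit of 20 | c1(OCc9ccccc9)cc(OCc9ccccc9)c2c(c1)O[C@H](c8ccc(OCc9ccccc9)c(OCc9ccccc9)c8)[C@@H](B)[C@@H]2c3c(OCc9ccccc9)c(Br)c4c(c3OCc9ccccc9)[C@@H](c5c(OCc9ccccc9)c(Br)c6c(c5OCc9ccccc9)C[C@@H](OCc9ccccc9)[C@@H](c8ccc(OCc9ccccc9)c(OCc9ccccc9)c8)O6)[C@H](OCc9ccccc9)[C@@H](c8ccc(OCc9ccccc9)c(OCc9ccccc9)c8)O4 | intermediate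
22 | 5,7,3′,4′-tetra-O-benzylcatechin-(4α→6)-8-bromo-3,5,7,3′,4′-penta-O-benzylcatechin-(4α→6)-8-bromo-3,5,7,3′,4′-penta-O-benzylepicatechin (top 3-OH free) | c1(OCc9ccccc9)cc(OCc9ccccc9)c2c(c1)O[C@H](c8ccc(OCc9ccccc9)c(OCc9ccccc9)c8)[C@@H](O)[C@@H]2c3c(OCc9ccccc9)c(Br)c4c(c3OCc9ccccc9)[C@@H](c5c(OCc9ccccc9)c(Br)c6c(c5OCc9ccccc9)C[C@@H](OCc9ccccc9)[C@@H](c8ccc(OCc9ccccc9)c(OCc9ccccc9)c8)O6)[C@H](OCc9ccccc9)[C@@H](c8ccc(OCc9ccccc9)c(OCc9ccccc9)c8)O4 | intermediate
23 | catechin-(4α→6)-catechin-(4α→6)-epicatechin, CNP0163146.3 | Oc1cc(O)c2c(c1)O[C@H](c1ccc(O)c(O)c1)[C@@H](O)[C@@H]2c1c(O)cc2c(c1O)[C@@H](c1c(O)cc3c(c1O)C[C@@H](O)[C@@H](c1ccc(O)c(O)c1)O3)[C@H](O)[C@@H](c1ccc(O)c(O)c1)O2 | target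

Total step count: 13 steps.
Longest linear sequence: 11 steps (steps 3–13, from (+)-catechin); the epicatechin branch joins at step 6.

Steps most likely to fail

Step 10 (pyrone to ring A). The Claisen closure may stall at the stabilised C8 enolate of 18, or alkoxide may open the 4H-pyran ring by addition–elimination at C8a. In the fallback, ring A is brought in ready-made and not made from the pyrone. Chalcone 14 and commercial 3,5-bis(benzyloxy)phenol undergo acid-catalysed Friedel–Crafts conjugate addition ortho to the phenol and cyclodehydration (TsOH·H2O, 4 Å MS, toluene, 60 °C), a known route to 2,4-diaryl-4H-chromenes. This should give 20 directly, together with the C4 epimer of 20, F1. The two are diastereomers and are separated by chromatography. The fallback sets out from 14 and comes back to the route at 20.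

Step 9 (Michael addition and cyclodehydration). The hindered, electron-rich aryl ketone may form its iminium ion too slowly, or the resident stereocentres may override the catalyst and give poor facial selectivity at C4. The fallback replaces conjugate addition by a Knoevenagel/hetero-Diels–Alder sequence. Ketone 13 is converted (Me3SiOTf, Et3N, CH2Cl2) into its silyl enol ether, 1-[3,4-bis(benzyloxy)phenyl]-1-(trimethylsilyloxy)ethene, F2. Aldehyde 12 and pyrone 15 are condensed (ethylenediammonium diacetate, toluene, 50 °C) to the 3-arylidene-6-methylpyran-2,4-dione, F3, a far stronger acceptor than the chalcone. F3 reacts with F2 in an inverse-electron-demand hetero-Diels–Alder reaction to give the 2-(trimethylsilyloxy)-3,4-dihydro-2H-pyran cycloadduct, F4. TsOH in toluene then eliminates the silanol to give 17 and the C4 epimer of 17, F5, which is removed by chromatography. The fallback sets out from 12 (with 13 and 15) and comes back at 17.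

Step 7 (formylation). Electrophilic attack of the bulky chloroiminium ion may be too slow at a carbon flanked by two buttressed benzyloxy groups, and acid may then erode the interflavan bond. The fallback replaces electrophilic formylation by halogenation and halogen–metal exchange. Iodination of 10 (NIS, cat. TFA, CH2Cl2/MeCN, 0 °C) with the much smaller iodonium electrophile should give the 6-iodo derivative of 10, F6. Iodine–magnesium exchange (iPrMgCl·LiCl, THF, −40 °C), which is selective over the two aryl bromides, followed by DMF and aqueous work-up should give 12. The fallback sets out from 10 and comes back at 12.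

Further compounds
F1 | step 10 | C4 epimer of 20 (C4 aryl β) | c1(OCc9ccccc9)cc(OCc9ccccc9)c2c(c1)OC(c8ccc(OCc9ccccc9)c(OCc9ccccc9)c8)=C[C@H]2c3c(OCc9ccccc9)c(Br)c4c(c3OCc9ccccc9)[C@@H](c5c(OCc9ccccc9)c(Br)c6c(c5OCc9ccccc9)C[C@@H](OCc9ccccc9)[C@@H](c8ccc(OCc9ccccc9)c(OCc9ccccc9)c8)O6)[C@H](OCc9ccccc9)[C@@H](c8ccc(OCc9ccccc9)c(OCc9ccccc9)c8)O4
F2 | step 9 | 1-[3,4-bis(benzyloxy)phenyl]-1-(trimethylsilyloxy)ethene | C=C(O[Si](C)(C)C)c1ccc(OCc2ccccc2)c(OCc2ccccc2)c1
F3 | step 9 | 3-[(10-6-yl)methylidene]-6-methyl-2H-pyran-2,4(3H)-dione (E/Z mixture at the exocyclic alkene) | CC1=CC(=O)C(=Cc3c(OCc9ccccc9)c(Br)c4c(c3OCc9ccccc9)[C@@H](c5c(OCc9ccccc9)c(Br)c6c(c5OCc9ccccc9)C[C@@H](OCc9ccccc9)[C@@H](c8ccc(OCc9ccccc9)c(OCc9ccccc9)c8)O6)[C@H](OCc9ccccc9)[C@@H](c8ccc(OCc9ccccc9)c(OCc9ccccc9)c8)O4)C(=O)O1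
F4 | step 9 | (4R)-2-[3,4-bis(benzyloxy)phenyl]-7-methyl-4-(10-6-yl)-2-(trimethylsilyloxy)-3,4-dihydro-2H,5H-pyrano[4,3-b]pyran-5-one (mixture at the ketal carbon C2) | CC1=CC2=C(C(=O)O1)[C@@H](c3c(OCc9ccccc9)c(Br)c4c(c3OCc9ccccc9)[C@@H](c5c(OCc9ccccc9)c(Br)c6c(c5OCc9ccccc9)C[C@@H](OCc9ccccc9)[C@@H](c8ccc(OCc9ccccc9)c(OCc9ccccc9)c8)O6)[C@H](OCc9ccccc9)[C@@H](c8ccc(OCc9ccccc9)c(OCc9ccccc9)c8)O4)CC(O[Si](C)(C)C)(c8ccc(OCc9ccccc9)c(OCc9ccccc9)c8)O2
F5 | step 9 | C4 epimer of 17, (4S) | CC1=CC2=C(C(=O)O1)[C@H](c3c(OCc9ccccc9)c(Br)c4c(c3OCc9ccccc9)[C@@H](c5c(OCc9ccccc9)c(Br)c6c(c5OCc9ccccc9)C[C@@H](OCc9ccccc9)[C@@H](c8ccc(OCc9ccccc9)c(OCc9ccccc9)c8)O6)[C@H](OCc9ccccc9)[C@@H](c8ccc(OCc9ccccc9)c(OCc9ccccc9)c8)O4)C=C(c8ccc(OCc9ccccc9)c(OCc9ccccc9)c8)O2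
F6 | step 7 | 6-iodo derivative of 10 (iodine on C6 of the upper unit) | Ic3c(OCc9ccccc9)c(Br)c4c(c3OCc9ccccc9)[C@@H](c5c(OCc9ccccc9)c(Br)c6c(c5OCc9ccccc9)C[C@@H](OCc9ccccc9)[C@@H](c8ccc(OCc9ccccc9)c(OCc9ccccc9)c8)O6)[C@H](OCc9ccccc9)[C@@H](c8ccc(OCc9ccccc9)c(OCc9ccccc9)c8)O4
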